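**The leftover.** What the impurity leaves of the catalyst is what works in Wednesday's flask. That flask holds 63.0 mM of free catalyst F, the catalyst charge less the impurity, taken one for one by my assumption. Thursday's run holds 113 mM.

all flasks: gas phase 200 mM (held); impurity 37 mM
- Wednesday's: solid substrate 2 M; free catalyst 5 mol%; the very flask that is asked about, followed so far
- Thursday's: solid substrate 2 M; free catalyst 7.5 mol%; run made earlier
- flask: solid substrate 2.0 M; free catalyst 5 mol%; time 2.5 min

| run | time / s | target / % | solid substrate / % |
|---|---|---|---|
| Wednesday's | 10.0 | 0.3 | 91.5 |
| Wednesday's | 20.0 | 0.8 | 85.7 |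
| Wednesday's | 30.0 | 1.4 | 77.7 |
| Thursday's | 10.0 | 0.1 | 91.6 |
| Thursday's | 15.0 | 0.3 | 88.4 |
| Thursday's | 25.0 | 1.7 | 81.2 |
| Thursday's | 40.0 | 3.7 | 70.0 |
| Thursday's | 60.0 | 7.7 | 57.4 |
| Thursday's | 120 | 22.9 | 23.4 |

(each reading ± 0.5 percentage points)

- solid, in amounts per volume of the solution: solid substrate
- the numbers in the tables scatter with a standard deviation of 0.5 percentage points
- at the start none of the solid substrate is in solution
- at the start none of the gas phase is in solution

* target at 2.5 min, in percent of the solid substrate charged
* the change that raises the amount of target at 2.5 min, in percent of the solid substrate charged most ("none" if none brings more than 2 percentage points) (alpha / zeta / delta / beta / none)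
* amount of target at 2.5 min, in percent of the solid substrate charged, after zeta

- alpha: doubling the dissolution coefficient of the solid substrate, all else as stated
- zeta: doubling the saturation concentration of gas phase, all else as stated
- delta: doubling the amount of free catalyst, all else as stated
- beta: doubling the solubility of the solid substrate, all else as stated

**In the flask.** Wednesday's solid reads 77.7% at 30.0 s, between Thursday's 81.2% at 25.0 s and 70.0% at 40.0 s, so these readings show no effect of the extra catalyst on dissolving.

**When you come.** I extend Thursday's last slope of target to 2.5 min and scale it by the ratio of F, which gives 17.0%. Doubling the catalyst lifts F to 163 mM, a factor of 2.59, so I pick delta. The gas order is unread, so I give zeta no figure.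

**Hands off.** Add no impurity. By my assumption each millimole per litre comes straight off F.

**The result.** The forecast says 21% (17% to 26%), delta as “the largest lever”, and 34% after zeta; the flask gives 18.7%, delta with a gain of 21 percentage points, and 28.3% after zeta.

    starting material + dissolved gas + free catalyst → free catalyst + target (k = 0.332 M⁻² s⁻¹)
    starting material + dissolved gas → uncatalysed product (k = 0.0301 M⁻¹ s⁻¹)
    solid substrate ⇌ starting material, rate k3*(cs3 - [starting material]) while solid is left; crystals form when [starting material] > cs3 (solubility = 2.00 M, k = 0.00853 s⁻¹)
    free catalyst + impurity → spent catalyst (k = 7.16 M⁻¹ s⁻¹)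
    gas phase ⇌ dissolved gas, rate k5*(csat - [dissolved gas]) (kL = 1.44 s⁻¹)

**Not at rest.** Let S be the catalysed constant times F over the uncatalysed constant, the selectivity factor. For this flask S is 0.695, and target over uncatalysed product reads 0.695. The neighbour with 0.063 M impurity has F of 37.0 mM and S of 0.408; it holds 11.6% target against 28.4% uncatalysed product. This flask still holds 43.3% starting material and 11.1% solid at 2.50 min. By 25.0 min both stand at 0%, uncatalysed product has reached 59.0%, and target has risen from 18.7% to 41.0%.

The earlier runs and the new flask were computed on assumed constants, and the scatter is random.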